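## Structural features

The target is an achiral diaryl ether: two hexasubstituted benzene rings joined only by the oxygen between C3 of ring A and C1' of ring B, with no stereocenter to set or preserve. Ring A carries C1 CO2Me, C2 Me, C3 O-aryl, C4 OH, C5 Me and C6 OH (hydrogen-bonded to the ester), and ring B carries C1' O-aryl, C2' CHO, C3' OH, C4' Cl, C5' Me and C6' CO2H. The ether oxygen is flanked by two ortho substituents on each ring (C2 Me and C4 OH; C2' CHO and C6' CO2H), so a direct aryl C–O coupling is the hard way into the molecule. The fragile points are the aldehyde between two oxygens, the aryl chloride (at risk under forcing hydrogenolysis), and the ring B acid, which is ortho/para-oxygenated (decarboxylation in hot acid) and can lactonize onto the C4 hydroxyl through a seven-membered ring. The real difficulty is regiocontrol on two fully substituted rings, together with the crowded ether, the two carboxyls that must end as one methyl ester and one free acid, and four phenolic oxygens that must be told apart. The key step exploits the fact that in ring A the ester carbon C1 is para to the oxygenated C4 and the ether carbon C3 is next to C4: C1, C2, C5 and C6 with their substituents are the diene carbons of a 2-pyranone-5-carboxylate and C3–C4 is an aryloxy-substituted ketene acetal, so the crowded ether reduces to O-alkylation of a ring B phenol. Ring B then keeps a single unsubstituted carbon, C2', where the aldehyde can be introduced last without a regiochemical question.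

## Logic of the disconnections

21 from 20. Three O–alkyl bonds are cut in one operation: the O–CH3 bonds at the C6 and C3' oxygens and the O–CH2Ph bond of the C6' ester. They are cut last because the free phenols and the acid chelate, ionize and can lactonize, and because both methyl ethers sit ortho to a carbonyl (C1 ester, C2' aldehyde), where a chelating Lewis acid removes them selectively. The gain is one deprotection step in place of three. The demand is that the Lewis acid spares the ring A methyl ester, the aldehyde and the chloride. A tert-butyl ester at C6' is not used: it would not be expected to survive the TiCl4 of the preceding step, and an acid set free there could be turned into an acyl chloride by the formylating agent and close onto the C4 oxygen.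

20 from 18. The C2'–CHO bond is cut. An aldehyde could not be carried through enolization and a hot reaction with a ketene acetal, and in 18 C2' is the only unsubstituted carbon of either oxygenated ring. The gain is removal of the most sensitive group. The demand is an electrophile small and reactive enough to enter between two oxygen substituents under conditions that leave the benzyl ester in place.

18 from 14 and 9. Ring A is cut at C2–C3 and C4–C5. This takes the more crowded ring apart in one step, replaces the tetra-ortho-substituted aryl ether by an aliphatic C–O bond, and delivers C4 as a free phenol and C6 as an ether, already differentiated. The demand is severe: a [4+2] addition between a tetrasubstituted diene and a trisubstituted electron-rich alkene, in the correct orientation, followed by loss of CO2 and of silanol.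

9 from 7, and 7 from 4 and 5. The two O–Si bonds are cut first, then the aryl-O–CH2 bond. The moisture-sensitive acetal is made last, and the ether becomes an SN2 reaction at a primary carbon. Two identical silyl groups are chosen so that the aromatizing elimination can only leave a silyl ether at C4. The demands are enolization that is faster than attack on the neighbouring benzyl ester and that does not metalate the C5' methyl group, and hydrolysis of the aliphatic ester only.

4 from 3, 3 from 2, 2 from 1. The cuts are the O–CH3 bond at the C3' oxygen, the C4'–Cl bond and the O–CH2Ph bond of the ester. Starting from the free acid 1 puts the benzyl ester on in the first step and avoids a later saponification. The demands are chlorination between hydroxyl and methyl and not between the two hydroxyls, alkylation of the non-chelated hydroxyl only, and benzylation of the carboxylate only.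

14 from 13, 13 from 11, 11 from 10. The cuts are the O–CH3 bond, then the lactone C–O bond together with the C–C bond to the acetyl carbon, then the C–CH3 bond. This reduces the diene partner to a symmetrical three-carbonyl chain. The demands are mono-methylation of 10, C-acylation at the unsubstituted methylene of 11, and O-methylation of 13 at the 4-oxygen, not at the lactone carbonyl oxygen.

## Other disconnections considered

Alternative 1: The cut runs through ring B at C5'–C6' and C2'–C3'.
- **Forward step.** The lithium dienolate of the β-aryloxycrotonate A2 would add through its α-carbon to methyl crotonate A3 and close by attack of its γ-carbon on the methyl ester, giving the 3-aryloxycyclohexenone A1. Dehydrogenation would then give the phenol A4.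
- **In favour.** It is an anionic annulation at low temperature, with bonds formed at less crowded carbons than in the chosen cycloaddition; on this point it is the better. Ring A would come whole from an aromatic precursor, the phenol A5.
- **Against.** Extended enolates of β-alkoxycrotonates can attack an acceptor through the γ-carbon first, which would give a regioisomeric ring. A1 is below the arene oxidation level. A4 has two open positions ortho to its hydroxyl (C2' and C4'), so the chlorination question that the chosen route meets at its cheap second step returns late, on the full skeleton. A5 needs an oxygen introduced at the last free position of its ring.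
- **Comparison.** The two stereocenters of A1 are lost on aromatization, as are the transient ones of the chosen route; the plans are equal there. About six operations would follow the annulation (aromatization, chlorination, O-protection, formylation, deprotections) against two after the chosen key step, so the route is expected to be several steps longer.

Alternative 2: The cut is at C1'–C6' and C4'–C5' of ring B, with the C6' carbonyl tied to the C4 oxygen.
- **Forward step.** Heating A7, in which the C3 oxygen of ring A carries a 3-chloro-4-methoxy-2-pyranon-6-yl group and the C4 oxygen a but-2-ynoate, would give the depsidone A6 by intramolecular [4+2] addition and loss of CO2.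
- **In favour.** The tether fixes the orientation. Chlorine and methoxy arrive with the pyranone, so no aromatic chlorination is needed. The lactone differentiates the two carboxyls and its final hydrolysis releases the acid and the C4 phenol together. On these three points it is the better plan. The pairing of an oxygenated pyranone with an ynoate is electronically matched and at least the equal of the chosen pair.
- **Against.** A7 contains a 6-aryloxy-2-pyranone, an enol-ester-like acyl donor sensitive to nucleophiles, with no short preparation evident. The adjacent C3 and C4 oxygens of ring A must be differentiated, and acyl migration between them is possible. The tether closes a seven-membered ring, so little entropic help and a high temperature are to be expected.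
- **Comparison.** Both plans rest on the same reaction type, a pyranone cycloaddition with CO2 extrusion. After the key step, formylation, O-demethylation and a lactone hydrolysis that spares the methyl ester remain, one step more than in the chosen plan, and the precursor is judged longer to make.

Alternative 3: The cut is at C5–C6, C3–C4 and C1–C6 of ring A.
- **Forward step.** Et3N would convert the acid chloride A9 into the aryloxy(vinyl)ketene A10, which the siloxyalkyne A11 would intercept by [2+2] addition. Electrocyclic opening of the cyclobutenone, six-electron ring closure and tautomerization would give A8.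
- **In favour.** The convergence equals that of the chosen plan, since the ether again comes from O-alkylation of a ring B phenol. Ring A would emerge with C6 as a free phenol and C4 as a silyl ether, so ring A needs no ether cleavage; on this point it is the better. The cascade should also run at lower temperature than the chosen cycloaddition.
- **Against.** A9 is a multifunctional acid chloride (enol ether, γ-ester, tert-butyl ester elsewhere in the molecule). Its preparation is estimated at four to five extra steps, and forming it next to a tert-butyl ester is delicate. Aryloxyketenes dimerize readily, the nucleophilic alkyne can attack the acid chloride directly, and A11 must be prepared and handled cold.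
- **Comparison.** After the key step the same formylation, an O-demethylation at C3', desilylation and ester cleavage are needed, so the count there is equal or one higher, and the total is judged two to three steps longer.

Key step: step 9

Assumption on the chemistry: 2,4-dihydroxy-6-methylbenzoic acid is taken as a purchasable equivalent of its methyl ester, and the ring B carboxyl is carried as a benzyl ester; neither changes the skeletons of the key-step partners.

## Route

Step 1
Reactants: 1 2,4-dihydroxy-6-methylbenzoic acid
Product: 2 benzyl 2,4-dihydroxy-6-methylbenzoate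
Conditions: BnBr (1.05 equiv), KHCO3, DMF, rt
Reagents that add atoms: benzyl bromide, BrCc1ccccc1
Why: SN2 O-alkylation of the carboxylate; hydrogencarbonate ionizes the acid but not the phenols, so only the ester should form.

Step 2
Reactants: 2 benzyl 2,4-dihydroxy-6-methylbenzoate
Product: 3 benzyl 3-chloro-4,6-dihydroxy-2-methylbenzoate
Conditions: SO2Cl2 (1.0 equiv), Et2O, 0 °C → rt
Reagents that add atoms: sulfuryl chloride, O=S(=O)(Cl)Cl
Why: Electrophilic aromatic chlorination; in 2,4-dihydroxybenzoates the position ortho to the free hydroxyl and para to the chelated one (here between hydroxyl and methyl) is the more reactive, and one equivalent at low temperature limits dichlorination.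

Step 3
Reactants: 3 benzyl 3-chloro-4,6-dihydroxy-2-methylbenzoate
Product: 4 benzyl 3-chloro-6-hydroxy-4-methoxy-2-methylbenzoate
Conditions: MeI (1.1 equiv), K2CO3 (1.1 equiv), acetone, 40 °C
Reagents that add atoms: iodomethane, CI
Why: Williamson ether synthesis; the hydroxyl para to the ester and ortho to chlorine is the more acidic and is free, while the other is held in a hydrogen bond to the ester carbonyl, so mono-O-methylation should be selective.

Step 4
Reactants: 4 benzyl 3-chloro-6-hydroxy-4-methoxy-2-methylbenzoate; 5 methyl bromoacetate
Product: 7 2-[2-(benzyloxycarbonyl)-4-chloro-5-methoxy-3-methylphenoxy]acetic acid, via methyl aryloxyacetate diester 6 (not isolated)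
Conditions: K2CO3, DMF, 50 °C; then LiOH, H2O/THF, 0 °C → rt; aq. HCl
Reagents that add atoms: lithium hydroxide, [Li+].[OH-]
Why: Williamson ether synthesis (SN2 at the primary α-halo ester) on the chelated phenoxide in a dipolar solvent. The unhindered, inductively activated aryloxyacetate is then saponified far faster than the benzyl benzoate, which is shielded by two ortho substituents.

Step 5
Reactants: 7 2-[2-(benzyloxycarbonyl)-4-chloro-5-methoxy-3-methylphenoxy]acetic acid
Product: 9 benzyl 6-{[2,2-bis(trimethylsilyloxy)ethenyl]oxy}-3-chloro-4-methoxy-2-methylbenzoate, via trimethylsilyl ester 8 (not isolated)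
Conditions: Me3SiCl (2.5 equiv), Et3N, THF, 0 °C; then LiN(SiMe3)2 (1.2 equiv), −78 °C → rt; filtration and concentration under Ar, used crude
Reagents that add atoms: chlorotrimethylsilane, C[Si](C)(C)Cl
Why: O-silylation of the acid, then kinetic enolization of the silyl ester with O-silylation in situ (standard formation of a bis(silyl) ketene acetal). The silyl chloride traps the enolate at −78 °C before it can close onto the neighbouring benzyl ester, and the silylamide base is too weak to metalate the C5' methyl group. The two silyloxy groups are identical, so no alkene geometry arises.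

Step 6
Reactants: 10 dimethyl 3-oxopentanedioate
Product: 11 dimethyl 2-methyl-3-oxopentanedioate
Conditions: NaH (1.0 equiv), THF, 0 °C; MeI (1.0 equiv), 0 °C → rt
Reagents that add atoms: iodomethane, CI
Why: C-alkylation of a β-keto ester enolate (SN2); one equivalent each of base and MeI should favour the mono-methyl compound, and unmethylated and dimethylated material is removed at this cheap stage.

Step 7
Reactants: 11 dimethyl 2-methyl-3-oxopentanedioate
Product: 13 methyl 4-hydroxy-3,6-dimethyl-2-oxo-2H-pyran-5-carboxylate, via C-acetylated triketo diester 12 (not isolated)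
Conditions: MgCl2, pyridine, AcCl, CH2Cl2, 0 °C → rt; aq. HCl; then cat. TsOH, toluene, reflux
Reagents that add atoms: acetyl chloride, CC(=O)Cl
Why: Magnesium-chelate C-acylation of the β-keto ester at its unsubstituted methylene, then acid-catalysed lactonization of the acetyl enol oxygen onto the distal ester, the only ester it can reach through a six-membered ring, giving the 4-hydroxy-2-pyranone.

Step 8
Reactants: 13 methyl 4-hydroxy-3,6-dimethyl-2-oxo-2H-pyran-5-carboxylate
Product: 14 methyl 4-methoxy-3,6-dimethyl-2-oxo-2H-pyran-5-carboxylate
Conditions: Me2SO4, K2CO3, acetone, reflux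
Reagents that add atoms: dimethyl sulfate, COS(=O)(=O)OC
Why: O-alkylation of the vinylogous acid; 4-hydroxy-2-pyranones are methylated by dimethyl sulfate and carbonate mainly at the 4-oxygen, which keeps the 2-pyranone form needed as the diene.

Step 9
Reactants: 14 methyl 4-methoxy-3,6-dimethyl-2-oxo-2H-pyran-5-carboxylate; 9 benzyl 6-{[2,2-bis(trimethylsilyloxy)ethenyl]oxy}-3-chloro-4-methoxy-2-methylbenzoate
Product: 18 benzyl 3-chloro-6-[2-hydroxy-4-methoxy-5-(methoxycarbonyl)-3,6-dimethylphenoxy]-4-methoxy-2-methylbenzoate, via bridged lactone adduct 15 (not isolated), via cyclohexadiene bis(silyloxy) intermediate 16 (not isolated), via aryl trimethylsilyl ether 17 (not isolated)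
Conditions: 9 (2.5 equiv), toluene, 130 °C, sealed tube, Ar; then aq. HCl, THF, rt
Reagents that add atoms: none
Why: This is an inverse-electron-demand Diels–Alder reaction of a 2-pyranone-5-carboxylate with a ketene acetal, the known way from such pyranones to 4-oxygenated benzoates. The electron-rich aryloxy-bearing carbon of 9 bonds to the pyranone carbon next to the ring oxygen (β to the 5-ester and δ to the lactone carbonyl), and the acetal carbon bonds to the carbon α to the lactone carbonyl, in a concerted but strongly asynchronous [4+2] addition that gives the bridged lactone 15. Retro-[4+2] loss of CO2 opens 15 to the cyclohexadiene 16, and elimination of Me3SiOH across C3–C4 (ring A numbering), the only aromatizing elimination open to 16 because C4 carries no hydrogen, gives 17; the acidic work-up frees the C4 phenol. The only ring closed is the six-membered carbocycle of ring A, formed intermolecularly by the cycloaddition itself. The three stereocenters of 15 and the one of 16 are erased on aromatization, so no stereocontrol is needed. The selectivity required is regiochemical: the donor polarization of 9 and the acceptor polarization of 14 are matched so that the ether oxygen arrives at C3 next to the C2 methyl and the new hydroxyl at C4 para to the ester. Because the two silyloxy groups are identical, C4 always ends as the labile silyl ether; heat and an excess of 9 answer the lower electrophilicity of the 4-methoxy pyranone, and unreacted 9 returns as 7 on hydrolysis.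

Step 10
Reactants: 18 benzyl 3-chloro-6-[2-hydroxy-4-methoxy-5-(methoxycarbonyl)-3,6-dimethylphenoxy]-4-methoxy-2-methylbenzoate
Product: 20 benzyl 3-chloro-5-formyl-6-[2-hydroxy-4-methoxy-5-(methoxycarbonyl)-3,6-dimethylphenoxy]-4-methoxy-2-methylbenzoate, via aryl(chloro)methyl methyl ether 19 (not isolated)
Conditions: Cl2CHOMe, TiCl4, CH2Cl2, −78 → 0 °C; then aq. HCl
Reagents that add atoms: dichloromethyl methyl ether, COC(Cl)Cl; water, O
Why: Rieche formylation (Friedel–Crafts attack on the chloro(methoxy)carbenium ion, then hydrolysis of 19). C2' is the only unsubstituted carbon of the two oxygenated rings and is activated by two ortho oxygens and a para methyl, so no regiochemical choice exists. The benzyl ester is expected to tolerate TiCl4 at or below 0 °C, and any formate formed at the C4 oxygen is hydrolysed on work-up.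

Step 11
Reactants: 20 benzyl 3-chloro-5-formyl-6-[2-hydroxy-4-methoxy-5-(methoxycarbonyl)-3,6-dimethylphenoxy]-4-methoxy-2-methylbenzoate
Product: 21 3-chloro-6-[2,4-dihydroxy-5-(methoxycarbonyl)-3,6-dimethylphenoxy]-5-formyl-4-hydroxy-2-methylbenzoic acid
Conditions: BCl3 (excess), CH2Cl2, −78 °C → rt; then H2O
Reagents that add atoms: none
Why: Lewis-acid dealkylation: BCl3 bridges each carbonyl oxygen and the neighbouring methoxy oxygen (C6 beside the ester, C3' beside the aldehyde) and chloride removes the methyl group, while the benzyl ester is cleaved at its benzylic C–O bond. The ring A methyl ester, held in the boron chelate and offering no stabilized alkyl group, should remain. Both rings are fully substituted, so the benzyl fragment cannot re-enter.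

## Compound list

1 | 2,4-dihydroxy-6-methylbenzoic acid | Cc1cc(O)cc(O)c1C(=O)O | starting material
2 | benzyl 2,4-dihydroxy-6-methylbenzoate | Cc1cc(O)cc(O)c1C(=O)OCc1ccccc1 | intermediate
3 | benzyl 3-chloro-4,6-dihydroxy-2-methylbenzoate | Cc1c(Cl)c(O)cc(O)c1C(=O)OCc1ccccc1 | intermediate
4 | benzyl 3-chloro-6-hydroxy-4-methoxy-2-methylbenzoate | COc1cc(O)c(C(=O)OCc2ccccc2)c(C)c1Cl | intermediate
5 | methyl bromoacetate | COC(=O)CBr | starting material
6 | benzyl 3-chloro-4-methoxy-6-(2-methoxy-2-oxoethoxy)-2-methylbenzoate | COC(=O)COc1cc(OC)c(Cl)c(C)c1C(=O)OCc1ccccc1 | intermediate (not isolated)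
7 | 2-[2-(benzyloxycarbonyl)-4-chloro-5-methoxy-3-methylphenoxy]acetic acid | OC(=O)COc1cc(OC)c(Cl)c(C)c1C(=O)OCc1ccccc1 | intermediate
8 | trimethylsilyl 2-[2-(benzyloxycarbonyl)-4-chloro-5-methoxy-3-methylphenoxy]acetate | C[Si](C)(C)OC(=O)COc1cc(OC)c(Cl)c(C)c1C(=O)OCc1ccccc1 | intermediate (not isolated)
9 | benzyl 6-{[2,2-bis(trimethylsilyloxy)ethenyl]oxy}-3-chloro-4-methoxy-2-methylbenzoate | C[Si](C)(C)OC(O[Si](C)(C)C)=COc1cc(OC)c(Cl)c(C)c1C(=O)OCc1ccccc1 | intermediate
10 | dimethyl 3-oxopentanedioate | COC(=O)CC(=O)CC(=O)OC | starting material
11 | dimethyl 2-methyl-3-oxopentanedioate (racemic, configurationally labile) | COC(=O)CC(=O)C(C)C(=O)OC | intermediate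
12 | dimethyl 2-acetyl-4-methyl-3-oxopentanedioate (enolized, no defined configuration) | COC(=O)C(C)C(=O)C(C(C)=O)C(=O)OC | intermediate (not isolated)
13 | methyl 4-hydroxy-3,6-dimethyl-2-oxo-2H-pyran-5-carboxylate | COC(=O)c1c(C)oc(=O)c(C)c1O | intermediate
14 | methyl 4-methoxy-3,6-dimethyl-2-oxo-2H-pyran-5-carboxylate | COC(=O)c1c(C)oc(=O)c(C)c1OC | intermediate
15 | methyl 7-[2-(benzyloxycarbonyl)-4-chloro-5-methoxy-3-methylphenoxy]-5-methoxy-1,4-dimethyl-3-oxo-8,8-bis(trimethylsilyloxy)-2-oxabicyclo[2.2.2]oct-5-ene-6-carboxylate (racemic, configuration at C7 not controlled) | CC12OC(=O)C(C)(C(OC)=C1C(=O)OC)C(O[Si](C)(C)C)(O[Si](C)(C)C)C2Oc1cc(OC)c(Cl)c(C)c1C(=O)OCc1ccccc1 | intermediate (not isolated)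
16 | methyl 3-[2-(benzyloxycarbonyl)-4-chloro-5-methoxy-3-methylphenoxy]-6-methoxy-2,5-dimethyl-4,4-bis(trimethylsilyloxy)cyclohexa-1,5-diene-1-carboxylate (racemic) | COC(=O)C1=C(C)C(Oc2cc(OC)c(Cl)c(C)c2C(=O)OCc2ccccc2)C(O[Si](C)(C)C)(O[Si](C)(C)C)C(C)=C1OC | intermediate (not isolated)
17 | benzyl 3-chloro-4-methoxy-6-[4-methoxy-5-(methoxycarbonyl)-3,6-dimethyl-2-(trimethylsilyloxy)phenoxy]-2-methylbenzoate | COC(=O)c1c(C)c(Oc2cc(OC)c(Cl)c(C)c2C(=O)OCc2ccccc2)c(O[Si](C)(C)C)c(C)c1OC | intermediate (not isolated)
18 | benzyl 3-chloro-6-[2-hydroxy-4-methoxy-5-(methoxycarbonyl)-3,6-dimethylphenoxy]-4-methoxy-2-methylbenzoate | COC(=O)c1c(C)c(Oc2cc(OC)c(Cl)c(C)c2C(=O)OCc2ccccc2)c(O)c(C)c1OC | intermediate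
19 | benzyl 3-chloro-5-[chloro(methoxy)methyl]-6-[2-hydroxy-4-methoxy-5-(methoxycarbonyl)-3,6-dimethylphenoxy]-4-methoxy-2-methylbenzoate (racemic, titanium-bound) | COC(=O)c1c(C)c(Oc2c(C(Cl)OC)c(OC)c(Cl)c(C)c2C(=O)OCc2ccccc2)c(O)c(C)c1OC | intermediate (not isolated)
20 | benzyl 3-chloro-5-formyl-6-[2-hydroxy-4-methoxy-5-(methoxycarbonyl)-3,6-dimethylphenoxy]-4-methoxy-2-methylbenzoate | COC(=O)c1c(C)c(Oc2c(C=O)c(OC)c(Cl)c(C)c2C(=O)OCc2ccccc2)c(O)c(C)c1OC | intermediate
21 | 3-chloro-6-[2,4-dihydroxy-5-(methoxycarbonyl)-3,6-dimethylphenoxy]-5-formyl-4-hydroxy-2-methylbenzoic acid | COC(=O)c1c(C)c(Oc2c(C=O)c(O)c(Cl)c(C)c2C(=O)O)c(O)c(C)c1O | target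

## Step count and least certain steps

Total: 11 steps. Longest linear sequence: 8 steps (steps 1–5, then 9–11); the pyranone branch (steps 6–8) joins at step 9.

Step 9 (key step). The most likely failure is that the cycloaddition is slower than the thermal or hydrolytic decay of 9. Both bond-forming termini of the diene carry methyl groups, the 4-methoxy group lowers the electrophilicity of 14, and the attacking carbon of 9 carries a bulky ortho-substituted aryloxy group; only 14 and 7 would then be recovered. The fallback sets out from 4 and comes back at 18 by a copper-catalysed Ullmann-type ether synthesis. Methyl 2,4-dihydroxy-3,6-dimethylbenzoate F1 (purchased) would be iodinated at its single free ring position (N-iodosuccinimide, cat. CF3CO2H, MeCN) to methyl 2,4-dihydroxy-5-iodo-3,6-dimethylbenzoate F2. Allylation of the non-chelated hydroxyl (allyl bromide, K2CO3, acetone) should give methyl 2-hydroxy-5-iodo-3,6-dimethyl-4-(prop-2-enyloxy)benzoate F3, and methylation of the chelated one (MeI, K2CO3, DMF, 60 °C) methyl 5-iodo-2-methoxy-3,6-dimethyl-4-(prop-2-enyloxy)benzoate F4. Coupling of F4 with 4 (CuI, picolinic acid, K3PO4, DMSO, 90 °C) should give benzyl 3-chloro-4-methoxy-6-[4-methoxy-5-(methoxycarbonyl)-3,6-dimethyl-2-(prop-2-enyloxy)phenoxy]-2-methylbenzoate F5, and removal of the allyl group (Pd(PPh3)4, morpholine, THF, rt) would return 18. The price is a hindered C–O coupling and four extra steps.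

Step 5. The enolate may close onto the neighbouring benzyl ester (Dieckmann-type ring closure to a benzofuranone) before it is silylated, and the acetal may hydrolyse during handling. The fallback sets out from 7 and comes back at 18 without any metal enolate. Treatment of 7 with tBuMe2SiOSO2CF3 and Et3N (CH2Cl2, 0 °C → rt) should give first tert-butyldimethylsilyl 2-[2-(benzyloxycarbonyl)-4-chloro-5-methoxy-3-methylphenoxy]acetate F6 and then, by amine/silyl triflate enolization, the more robust benzyl 6-{[2,2-bis(tert-butyldimethylsilyloxy)ethenyl]oxy}-3-chloro-4-methoxy-2-methylbenzoate F7. Heating F7 with 14 as in step 9 should give benzyl 6-[2-(tert-butyldimethylsilyloxy)-4-methoxy-5-(methoxycarbonyl)-3,6-dimethylphenoxy]-3-chloro-4-methoxy-2-methylbenzoate F8, and Bu4NF/AcOH in THF would free the phenol to give 18.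

Step 10. The electrophile may fail to enter the crowded C2' position, or TiCl4 may cleave the benzyl ester, after which the acid could be activated by the reagent and lactonize onto the C4 oxygen. The fallback sets out from 18 and comes back at 20, with a smaller electrophile and a nucleophilic formylation. Bromination (N-bromosuccinimide, MeCN, 0 °C) should give benzyl 5-bromo-3-chloro-6-[2-hydroxy-4-methoxy-5-(methoxycarbonyl)-3,6-dimethylphenoxy]-4-methoxy-2-methylbenzoate F9. Deprotonation of the phenol (MeMgCl), bromine–magnesium exchange (iPrMgCl·LiCl, THF, −15 °C → rt) and trapping with DMF would then give 20; both esters are shielded by two ortho substituents.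

Step 11. The three cleavages may not keep pace: the benzyl ester may need temperatures at which the ring A methyl ester starts to cleave, or at which the ring B acyl group is activated and lactonizes. The fallback sets out from 20 and comes back at 21 by splitting the deprotection in two. BCl3 at −78 → −20 °C would remove only the two chelated methyl groups, to give benzyl 3-chloro-6-[2,4-dihydroxy-5-(methoxycarbonyl)-3,6-dimethylphenoxy]-5-formyl-4-hydroxy-2-methylbenzoate F10. Hydrogenolysis (H2, 1 atm, Pd/C, EtOAc, rt, monitored) would then remove the benzyl group; the aldehyde, by then chelated, and the aryl chloride should be slow to react under neutral conditions.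

Step 2. Chlorination may occur between the two hydroxyls, or twice. The fallback sets out from 2 and comes back at 4 with the order reversed, so that a single free hydroxyl directs. Methylation of the non-chelated hydroxyl (MeI, K2CO3, acetone) would give benzyl 2-hydroxy-4-methoxy-6-methylbenzoate F11, and chlorination (SO2Cl2, CH2Cl2, 0 °C) para to the remaining hydroxyl would give 4.

Step 6. Over-methylation and proton exchange may give a statistical mixture of un-, mono- and dimethylated diester. The fallback sets out from 10 and comes back at 13, introducing the methyl group after ring formation, where the ring carbon between the two oxygenated carbons is the only nucleophilic one. Acylation and lactonization of 10 under the conditions of step 7 should give methyl 4-hydroxy-6-methyl-2-oxo-2H-pyran-5-carboxylate F12. Condensation with formaldehyde and thiophenol (cat. piperidine/AcOH, EtOH, reflux) would give methyl 4-hydroxy-6-methyl-2-oxo-3-[(phenylsulfanyl)methyl]-2H-pyran-5-carboxylate F13, and desulfurization with Raney Ni (EtOH, rt) would give 13.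

## Further compounds

F1 | step 9 | methyl 2,4-dihydroxy-3,6-dimethylbenzoate (purchased) | COC(=O)c1c(C)cc(O)c(C)c1O
F2 | step 9 | methyl 2,4-dihydroxy-5-iodo-3,6-dimethylbenzoate | COC(=O)c1c(C)c(I)c(O)c(C)c1O
F3 | step 9 | methyl 2-hydroxy-5-iodo-3,6-dimethyl-4-(prop-2-enyloxy)benzoate | COC(=O)c1c(C)c(I)c(OCC=C)c(C)c1O
F4 | step 9 | methyl 5-iodo-2-methoxy-3,6-dimethyl-4-(prop-2-enyloxy)benzoate | COC(=O)c1c(C)c(I)c(OCC=C)c(C)c1OC
F5 | step 9 | benzyl 3-chloro-4-methoxy-6-[4-methoxy-5-(methoxycarbonyl)-3,6-dimethyl-2-(prop-2-enyloxy)phenoxy]-2-methylbenzoate | COC(=O)c1c(C)c(Oc2cc(OC)c(Cl)c(C)c2C(=O)OCc2ccccc2)c(OCC=C)c(C)c1OC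
F6 | step 5 | tert-butyldimethylsilyl 2-[2-(benzyloxycarbonyl)-4-chloro-5-methoxy-3-methylphenoxy]acetate | CC(C)(C)[Si](C)(C)OC(=O)COc1cc(OC)c(Cl)c(C)c1C(=O)OCc1ccccc1
F7 | step 5 | benzyl 6-{[2,2-bis(tert-butyldimethylsilyloxy)ethenyl]oxy}-3-chloro-4-methoxy-2-methylbenzoate | CC(C)(C)[Si](C)(C)OC(O[Si](C)(C)C(C)(C)C)=COc1cc(OC)c(Cl)c(C)c1C(=O)OCc1ccccc1
F8 | step 5 | benzyl 6-[2-(tert-butyldimethylsilyloxy)-4-methoxy-5-(methoxycarbonyl)-3,6-dimethylphenoxy]-3-chloro-4-methoxy-2-methylbenzoate | COC(=O)c1c(C)c(Oc2cc(OC)c(Cl)c(C)c2C(=O)OCc2ccccc2)c(O[Si](C)(C)C(C)(C)C)c(C)c1OC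
F9 | step 10 | benzyl 5-bromo-3-chloro-6-[2-hydroxy-4-methoxy-5-(methoxycarbonyl)-3,6-dimethylphenoxy]-4-methoxy-2-methylbenzoate | COC(=O)c1c(C)c(Oc2c(Br)c(OC)c(Cl)c(C)c2C(=O)OCc2ccccc2)c(O)c(C)c1OC
F10 | step 11 | benzyl 3-chloro-6-[2,4-dihydroxy-5-(methoxycarbonyl)-3,6-dimethylphenoxy]-5-formyl-4-hydroxy-2-methylbenzoate | COC(=O)c1c(C)c(Oc2c(C=O)c(O)c(Cl)c(C)c2C(=O)OCc2ccccc2)c(O)c(C)c1O
F11 | step 2 | benzyl 2-hydroxy-4-methoxy-6-methylbenzoate | COc1cc(C)c(C(=O)OCc2ccccc2)c(O)c1
F12 | step 6 | methyl 4-hydroxy-6-methyl-2-oxo-2H-pyran-5-carboxylate | COC(=O)c1c(C)oc(=O)cc1O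
F13 | step 6 | methyl 4-hydroxy-6-methyl-2-oxo-3-[(phenylsulfanyl)methyl]-2H-pyran-5-carboxylate | COC(=O)c1c(C)oc(=O)c(CSc2ccccc2)c1O
A1 | alternative 1 | tert-butyl 2-[2,4-bis(benzyloxy)-5-(methoxycarbonyl)-3,6-dimethylphenoxy]-6-methyl-4-oxocyclohex-2-ene-1-carboxylate (racemic diastereomer mixture) | CC1CC(=O)C=C(Oc2c(C)c(C(=O)OC)c(OCc3ccccc3)c(C)c2OCc2ccccc2)C1C(=O)OC(C)(C)C
A2 | alternative 1 | tert-butyl (E)-3-[2,4-bis(benzyloxy)-5-(methoxycarbonyl)-3,6-dimethylphenoxy]but-2-enoate | C/C(Oc1c(C)c(C(=O)OC)c(OCc2ccccc2)c(C)c1OCc1ccccc1)=C\C(=O)OC(C)(C)C
A3 | alternative 1 | methyl (E)-but-2-enoate | C/C=C/C(=O)OC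
A4 | alternative 1 | tert-butyl 6-[2,4-bis(benzyloxy)-5-(methoxycarbonyl)-3,6-dimethylphenoxy]-4-hydroxy-2-methylbenzoate | Cc1cc(O)cc(Oc2c(C)c(C(=O)OC)c(OCc3ccccc3)c(C)c2OCc2ccccc2)c1C(=O)OC(C)(C)C
A5 | alternative 1 | methyl 2,4-bis(benzyloxy)-5-hydroxy-3,6-dimethylbenzoate | COC(=O)c1c(C)c(O)c(OCc2ccccc2)c(C)c1OCc1ccccc1
A6 | alternative 2 | depsidone of the des-formyl 3'-O-methyl target (seven-membered lactone from the C6' carbonyl to the C4 oxygen) | COC(=O)c1c(C)c2Oc3cc(OC)c(Cl)c(C)c3C(=O)Oc2c(C)c1O
A7 | alternative 2 | methyl 4-(but-2-ynoyloxy)-3-[(5-chloro-4-methoxy-6-oxo-6H-pyran-2-yl)oxy]-6-hydroxy-2,5-dimethylbenzoate | COC(=O)c1c(C)c(Oc2cc(OC)c(Cl)c(=O)o2)c(OC(=O)C#CC)c(C)c1O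
A8 | alternative 3 | tert-butyl 3-chloro-6-[4-hydroxy-5-(methoxycarbonyl)-3,6-dimethyl-2-(triisopropylsilyloxy)phenoxy]-4-methoxy-2-methylbenzoate | COC(=O)c1c(C)c(Oc2cc(OC)c(Cl)c(C)c2C(=O)OC(C)(C)C)c(O[Si](C(C)C)(C(C)C)C(C)C)c(C)c1O
A9 | alternative 3 | methyl 4-[2-(tert-butoxycarbonyl)-4-chloro-5-methoxy-3-methylphenoxy]-5-chloro-3-methyl-5-oxopent-3-enoate (either alkene isomer) | COC(=O)CC(C)=C(Oc1cc(OC)c(Cl)c(C)c1C(=O)OC(C)(C)C)C(Cl)=O
A10 | alternative 3 | tert-butyl 3-chloro-4-methoxy-6-[(5-methoxy-3-methyl-1,5-dioxopenta-1,3-dien-2-yl)oxy]-2-methylbenzoate (aryloxy(vinyl)ketene, alkene geometry not fixed) | COC(=O)C=C(C)C(=C=O)Oc1cc(OC)c(Cl)c(C)c1C(=O)OC(C)(C)C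
A11 | alternative 3 | 1-(triisopropylsilyloxy)prop-1-yne | CC#CO[Si](C(C)C)(C(C)C)C(C)C
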